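The data were generated by integration from invented constants; noise was put on by code.

**Reagent cover in oak and ash**

| setting | teal | blue | ash | oak |
|---|---|---|---|---|
| solid substrate | 0.10 M | 0.10 M | 0.10 M | 0.10 M |
| reagent | 0.30 M (fed, over 80 min) | 0.40 M (fed, over 80 min) | 0.200 M (fed, over 80 min) | 0.200 M (fed, over 80 min) |
| scavenger | 0.10 M | 0.10 M | 0.150 M | 0.100 M |
| remark | run made earlier; the fed solution adds 0.25 times the starting volume | run made earlier; the fed solution adds 0.25 times the starting volume | the fed solution adds 0.25 times the starting volume | the fed solution adds 0.25 times the starting volume |
| time |  |  | 6.0 h | 6.0 h |

- teal (time / min: solid substrate / %, double product / %): 20.0: 92, 0; 40.0: 78, 14; 50.0: 76, 20; 80.0: 63, 35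
- blue (time / min: solid substrate / %, double product / %): 10.0: 94, 3; 25.0: 88, 6; 50.0: 78, 20; 80.0: 59, 37

(scatter of a reading: 1.5 percentage points)

- released group is meant together with its idle adduct
- every charge counts on the volume at the start, and the solution that is fed holds the whole dose
- solid, in amounts per volume of the solution: solid substrate
- steps under discussion: 2 reagent -> homo dimer; scavenger + released group -> scavenged by-product; reagent + mono adduct -> double product + released group; solid substrate <-> starting material; reagent + released group <-> idle adduct; starting material + reagent -> mono adduct + released group
- at the start none of the solid substrate is in solution
- what has only dissolved of solid substrate counts as not reacted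
- no earlier run changes the charge of scavenger; that part of a forecast is a guess

1. part of the solid substrate that has reacted (what has only dissolved counts as not reacted) at the end, ash
2. part of the solid substrate that has reacted (what has only dissolved counts as not reacted) at the end, oak
3. what raising the concentration of scavenger from its lowest to its highest value here does to the part of the solid substrate that has reacted (what has only dissolved counts as not reacted) (changes below 5 percentage points count as none) (it rises / it falls / no change)

1. Slowness sits in the loss of solid substrate. After 80.0 min the teal run still holds 63% of it and the blue run 59%, though blue was charged 1.33 times the reagent of teal.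

2. In the teal run at that time, solid substrate and double product together read 98.0%, leaving hardly any for starting material and mono adduct. The reckoning here therefore treats the step from mono adduct to double product as fast: each solid substrate that goes on to double product takes two reagent.

3. At the pace read from teal, the solid is reckoned to last 3.60 h, shorter than the 6.0 h of oak and ash. So the end of these two flasks is reckoned from their reagent charge.

4. Oak and ash look nearly the same, and both have a reagent cover C of 100%. C is the reagent charge over twice the solid substrate charge, the share of the solid substrate that the reagent can bring to double product.

5. The flasks differ in scavenger, 0.100 M in oak against 0.150 M in ash, and scavenger has no place in C. This reckoning therefore expects the two to end within 5 percentage points of each other, with double product somewhat under C, so for the trend no change.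

6. The forecast differs. It gives 79% for ash and 69% for oak, so for the trend it rises, and reasons: “whatever the scavenger misses ties up reagent as idle adduct”.

The simulation gives 86.7% for ash and 85.0% for oak, a change of 1.7 points, so for the trend no change.

    2 reagent → homo dimer (k = 6.99 × 10⁻⁴ L mol⁻¹ s⁻¹)
    scavenger + released group → scavenged by-product (k = 0.0193 L mol⁻¹ s⁻¹)
    reagent + mono adduct → double product + released group (k = 0.155 L mol⁻¹ s⁻¹)
    solid substrate ⇌ starting material, rate k4*(cs4 - [starting material]) while solid is left; crystals form when [starting material] > cs4 (solubility = 35.0 mM, k = 2.18 × 10⁻⁴ s⁻¹)
    reagent + released group ⇌ idle adduct, settled at all times (K = 167 L mol⁻¹)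
    starting material + reagent → mono adduct + released group (k = 0.0338 L mol⁻¹ s⁻¹)

The reacted part of oak ends under its C of 100%, at 85.0%, with 0.49% of its reagent left, 15.0% as starting material and 0.0101 M of homo dimer. The neighbouring flask is oak with 0.080 M of reagent, so its C is 40.0%. That flask has 41.3% reacted at 6.00 h, with 0% of its reagent left, the limiting reagent. It holds 36.3% as double product, under that C, 4.93% as mono adduct and 41.9% as starting material.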